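## Retrosynthetic overview

1. Target 36 (germacrane numbering C1–C15 throughout) is a ten-membered ring C1–C10 with a ring-cis C1=C10, a ring-trans C4=C5 and a trans γ-lactone on C7/C8. The endgame removes the O14 PMB group, forms the O15 ester by Mitsunobu reaction, installs C11=C13 by Mannich/elimination and closes the lactone from C8–OH and a C12 acetal.
2. Structural feature: C8 (lactone oxygen) and C4 (the alkene carbon carrying C15) are 1,5-related across the ten-membered ring. A C4–C8 bond divides it into the cyclopentane C4–C5–C6–C7–C8 and the cycloheptene C4–C3–C2–C1=C10–C9–C8, in which C1=C10 can only be ring-cis.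
3. Key disconnection: C4–C8 cleavage by Grob fragmentation of the cis-fused bicyclo[5.3.0]decenol mesylate 23 (C8 alkoxide as donor, C5 mesylate cis to C15 as nucleofuge) to cyclodecadienone 25.
4. Ring order: cyclopentane (cyclopentane-1,3-dione; C4 by Michael/Wittig/hydroxymethylation, C5 by CBS desymmetrisation, C7 by aldol condensation and conjugate reduction, C8 by allylzinc addition), then cycloheptene (RCM), then the ten-membered ring (fragmentation), then the γ-lactone.

Key step: step 15

Assumption: 2,2-dimethoxyacetaldehyde (sold as a 60% aqueous solution, dried before use) and (R)-3-chloro-2-hydroxy-2-methylpropanoic acid are taken as purchasable.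

## Route

Step 1
Reactants: 1 cyclopentane-1,3-dione; 2 acrolein
Product: 3 2-(3-oxopropyl)cyclopentane-1,3-dione (rests as its cyclic enol hemiacetal)
Conditions: H2O, rt
Reagents that add atoms: none
Why: Michael addition of the acidic 1,3-dione to acrolein in water; the adduct closes to the enol hemiacetal, which has no C2–H left and so should not add a second acrolein.

Step 2
Reactants: 3 Michael adduct
Product: 4 2-(but-3-en-1-yl)cyclopentane-1,3-dione
Conditions: Ph3PCH3Br, KOtBu (excess), THF, 0 °C → rt; dilute HCl work-up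
Reagents that add atoms: methyltriphenylphosphonium bromide, C[P+](c1ccccc1)(c1ccccc1)c1ccccc1.[Br-]
Why: Wittig methylenation; the first equivalent of base opens the hemiacetal and stores the dione as its unreactive enolate, so only the aldehyde is olefinated.

Step 3
Reactants: 4 butenyl dione
Product: 5 2-(but-3-en-1-yl)-2-(hydroxymethyl)cyclopentane-1,3-dione
Conditions: 37% aq. CH2O, THF, rt
Reagents that add atoms: formaldehyde, C=O
Why: aldol-type hydroxymethylation of the 2-alkyl-1,3-dione enol at C2, which creates the quaternary (still prochiral) C4 with its C15 carbon.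

Step 4
Reactants: 5 hydroxymethyl dione
Product: 6 2-(but-3-en-1-yl)-2-{[tert-butyl(diphenyl)silyl]oxymethyl}cyclopentane-1,3-dione
Conditions: TBDPSCl, imidazole, CH2Cl2, 0 °C → rt
Reagents that add atoms: tert-butyl(chloro)diphenylsilane, CC(C)(C)[Si](Cl)(c1ccccc1)c1ccccc1
Why: silylation of the primary alcohol under conditions too mild for retro-aldol loss of formaldehyde; the bulky silyl ether is meant to make the C15 arm the larger C4 substituent for step 5.

Step 5
Reactants: 6 silyloxymethyl dione
Product: 7 (2R,3R)-hydroxy ketone (O5 cis to the C15 arm)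
Conditions: (S)-2-methyl-CBS-oxazaborolidine (0.2 equiv), catecholborane, toluene, −60 → −40 °C
Reagents that add atoms: none
Why: Corey–Bakshi–Shibata reduction: with the quaternary carbon as the large flank the (S)-catalyst should give the (R)-carbinol, and of the two enantiotopic carbonyls the one reduced should be that whose catalyst-preferred face lies anti to the bulky CH2OTBDPS arm, so that O5 ends cis to C15 and trans to the butenyl chain (4R,5R); catecholborane leaves the terminal alkene alone.

Step 6
Reactants: 7 hydroxy ketone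
Product: 8 (2R,3R)-3-(triethylsilyloxy) ketone
Conditions: TESOTf, 2,6-lutidine, CH2Cl2, −78 °C
Reagents that add atoms: triethylsilyl trifluoromethanesulfonate, CC[Si](CC)(CC)OS(=O)(=O)C(F)(F)F
Why: silyl triflate silylation of the hindered secondary alcohol; the ether blocks retro-aldol ring opening in the enolate steps and adds bulk on the O5 face.

Step 7
Reactants: 8 silyl ether ketone; 9 2,2-dimethoxyacetaldehyde
Product: 11 aldol adduct at C7 (mixture at the two new centres), via lithium enolate 10 (not isolated)
Conditions: LDA, THF, −78 °C; then 9 (anhydrous), −78 °C; aq. NH4Cl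
Reagents that add atoms: none
Why: directed aldol addition; C7 is the only enolisable position (C4 is quaternary) and the aldehyde has no α-hydrogen; both new centres are erased in steps 8 and 9.

Step 8
Reactants: 11 aldol adduct
Product: 13 (E)-7-(2,2-dimethoxyethylidene) enone, via aldol mesylate 12 (not isolated)
Conditions: MsCl, Et3N, CH2Cl2, 0 °C; then DBU, rt
Reagents that add atoms: none
Why: mesylation and E1cB elimination to the conjugated (E)-alkylidene ketone; the C6 hydrogens are not acidified, so the silyloxy group at C5 should not be eliminated.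

Step 9
Reactants: 13 enone
Product: 15 (2R,3R,5R)-ketone carrying the CH2CH(OMe)2 arm cis to O5, via lithium enolate 14 (not isolated)
Conditions: L-Selectride, THF, −78 °C; then 2,6-di-tert-butyl-4-methylphenol, −78 °C; aq. NH4Cl
Reagents that add atoms: none
Why: conjugate reduction of the s-cis exocyclic enone (carbonyl shielded by quaternary C4), then kinetic protonation of enolate 14 at C7 by the bulky phenol from the face anti to OSiEt3 and CH2OTBDPS, which should place the arm cis to O5 (7R); this 5,7-cis isomer is also the one expected at equilibrium.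

Step 10
Reactants: 16 3-chloro-2-(chloromethyl)prop-1-ene; 17 (4-methoxyphenyl)methanol
Product: 18 1-({[2-(chloromethyl)prop-2-en-1-yl]oxy}methyl)-4-methoxybenzene
Conditions: NaH, THF/DMF, Bu4NI (cat.), 16 in excess, 0 °C → rt
Reagents that add atoms: none
Why: Williamson ether synthesis at one of two equivalent allylic chlorides; the excess of dichloride suppresses the bis-ether.

Step 11
Reactants: 15 ketone; 18 allylic chloride
Product: 20 (1S,2R,3R,5R)-tertiary alcohol diene, via allylzinc chloride 19 (not isolated)
Conditions: Zn, LiCl, THF, rt; then 15, −40 → 0 °C; aq. NaHCO3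
Reagents that add atoms: none
Why: zinc insertion gives allylzinc 19, which adds through a six-membered SE2′ transition state to the C8 carbonyl from the face anti to the C7 arm, OSiEt3 and CH2OTBDPS, setting C8 (S) with the hydroxyl cis to C15 and the new chain cis to the butenyl chain.

Step 12
Reactants: 20 diene
Product: 21 cis-fused bicyclo[5.3.0]dec-1(10)-ene triethylsilyl ether
Conditions: Grubbs II (5 mol %), CH2Cl2 (high dilution), 40 °C
Reagents that add atoms: none
Why: ring-closing metathesis between the monosubstituted and the 1,1-disubstituted alkene held cis on C4 and C8 closes the seven-membered ring, in which C1=C10 is necessarily ring-cis.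

Step 13
Reactants: 21 bicyclic silyl ether
Product: 22 bicyclic C5,C8-diol
Conditions: HF·pyridine, pyridine, THF, 0 °C
Reagents that add atoms: none
Why: buffered fluoride desilylation; the secondary triethylsilyl ether is cleaved much faster than the primary TBDPS ether, and the buffered medium should not ionise the acetal.

Step 14
Reactants: 22 diol
Product: 23 C5 mesylate with free C8 tertiary alcohol (4R,5R,7R,8S)
Conditions: MsCl, Et3N, CH2Cl2, −20 → 0 °C
Reagents that add atoms: methanesulfonyl chloride, CS(=O)(=O)Cl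
Why: sulfonylation (via sulfene) of the secondary C5 hydroxyl with retention at C5, the tertiary C8 hydroxyl being unreactive at this temperature.

Step 15
Reactants: 23 hydroxy mesylate
Product: 25 (7R)-cyclodeca-1(10),4-dien-8-one with ring-cis C1=C10 and ring-trans C4=C5, via potassium alkoxide 24 (not isolated)
Conditions: KHMDS (1.0 equiv), THF, −78 → 0 °C; pH 7 buffer
Reagents that add atoms: none
Why: One equivalent of KHMDS deprotonates the C8 tertiary hydroxyl and alkoxide 24 should fragment in a concerted Grob manner: the O–C8 bond becomes the C8 carbonyl, the C4–C8 ring-fusion σ bond breaks, the C4=C5 π bond forms and mesylate leaves from C5. The closest known reaction type is the base-induced (Wharton-type) fragmentation of bicyclic 1,3-diol monosulfonates of the decalin and hydrindane series to medium-ring (E)-cycloalkenones. No ring is closed by bond formation: the ten-membered ring appears when the bond shared by the cyclopentane and the cycloheptene is cut, so no macrocyclisation is involved. No stereocentre is created; the ring-trans C4=C5 geometry follows from the antiperiplanar C5–OMs/C4–C8 arrangement with the mesylate cis to the C15 arm and trans to C3, which leaves C6 and C3 trans across the new double bond, while the ring-cis C1=C10 alkene is carried over unchanged. The step needs fragmentation to outrun oxetane formation, elimination and enolisation of the product: the cis O8/O5 relationship rules out backside attack of the alkoxide on C5, the flexible cis-fused skeleton lets the C5–O bond approach the antiperiplanar alignment with C4–C8 (about 160°), and exactly one equivalent of a non-nucleophilic amide at low temperature leaves no base to epimerise C7 or to conjugate the β,γ-unsaturated ketone.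

Step 16
Reactants: 25 cyclodecadienone
Product: 26 (7R,8S)-alcohol
Conditions: (R)-2-methyl-CBS-oxazaborolidine (1 equiv), catecholborane, toluene/CH2Cl2, −78 °C
Reagents that add atoms: none
Why: Corey–Bakshi–Shibata reduction under reagent control; with the branched C7 as large and C9H2 as small flank the (R)-catalyst should deliver hydride to give the (8S)-carbinol, and the neutral, cold conditions leave C7 and the β,γ-alkene untouched.

Step 17
Reactants: 26 hydroxy acetal
Product: 27 8,12-lactol (both C12 epimers)
Conditions: AcOH/THF/H2O (3:1:1), 40 °C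
Reagents that add atoms: water, O
Why: mild acid hydrolysis of the dimethyl acetal; the aldehyde is captured by the C8 hydroxyl as the five-membered lactol, and the ring alkenes, deactivated by their allylic oxygens, should resist transannular cyclisation.

Step 18
Reactants: 27 lactol
Product: 28 trans-fused γ-lactone (7R,8S)
Conditions: TPAP (5 mol %), NMO, 4 Å MS, CH2Cl2, rt
Reagents that add atoms: none
Why: Ley–Griffith oxidation of the lactol to the lactone; the trans ring fusion is fixed by C7 (step 9) and C8 (step 16), neither of which is touched.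

Step 19
Reactants: 28 lactone
Product: 30 11-(dimethylaminomethyl) lactone, via lithium lactone enolate 29 (not isolated)
Conditions: LiHMDS, THF, −78 °C; then Eschenmoser's salt, −78 → 0 °C
Reagents that add atoms: N,N-dimethylmethyleneiminium iodide, C=[N+](C)C.[I-]
Why: Mannich reaction of the lactone enolate with the iminium salt; the C11 configuration is irrelevant because it is lost in step 20.

Step 20
Reactants: 30 Mannich base
Product: 32 α-methylene lactone (C14 OPMB, C15 OTBDPS), via trimethylammonium iodide 31 (not isolated)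
Conditions: MeI, MeOH, rt; then aq. NaHCO3, rt
Reagents that add atoms: none
Why: N-quaternisation followed by E1cB (Hofmann-type) loss of trimethylamine gives the exocyclic C11=C13 alkene.

Step 21
Reactants: 32 silyl ether
Product: 33 C15 allylic alcohol
Conditions: TBAF, AcOH (1:1), THF, 0 °C → rt
Reagents that add atoms: none
Why: fluoride desilylation buffered with acetic acid so that no free alkoxide or fluoride adds to the methylene lactone; the PMB ether is inert.

Step 22
Reactants: 33 C15 alcohol; 34 (R)-3-chloro-2-hydroxy-2-methylpropanoic acid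
Product: 35 C15 (R)-3-chloro-2-hydroxy-2-methylpropanoate with C14 OPMB
Conditions: PPh3, DIAD, THF, 0 °C (betaine pre-formed); then 34 and 33, 0 °C → rt
Reagents that add atoms: none
Why: Mitsunobu esterification; the carboxylic acid is the only pronucleophile acidic enough, its tertiary hydroxyl cannot be activated, and the primary allylic C15 alcohol is displaced at carbon, so the stereocentre of the acid is not involved.

Step 23
Reactants: 35 PMB ether
Product: 36 target CNP0239315.1
Conditions: DDQ, CH2Cl2/pH 7 buffer (10:1), 0 °C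
Reagents that add atoms: none
Why: oxidative cleavage of the PMB ether at its electron-rich benzylic position; the ester, chlorohydrin and methylene lactone are inert to DDQ at 0 °C.

## Compound list

1 | cyclopentane-1,3-dione | O=C1CCC(=O)C1 | starting material
2 | acrolein | C=CC=O | starting material
3 | 2-(3-oxopropyl)cyclopentane-1,3-dione (open form drawn; rests as the cyclic enol hemiacetal) | O=CCCC1C(=O)CCC1=O | intermediate
4 | 2-(but-3-en-1-yl)cyclopentane-1,3-dione | C=CCCC1C(=O)CCC1=O | intermediate
5 | 2-(but-3-en-1-yl)-2-(hydroxymethyl)cyclopentane-1,3-dione | C=CCCC1(CO)C(=O)CCC1=O | intermediate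
6 | 2-(but-3-en-1-yl)-2-{[tert-butyl(diphenyl)silyl]oxymethyl}cyclopentane-1,3-dione | C=CCCC1(CO[Si](c2ccccc2)(c2ccccc2)C(C)(C)C)C(=O)CCC1=O | intermediate
7 | (2R,3R)-2-(but-3-en-1-yl)-2-{[tert-butyl(diphenyl)silyl]oxymethyl}-3-hydroxycyclopentan-1-one (OH cis to the silyloxymethyl arm) | O=C1CC[C@@H](O)[C@@]1(CCC=C)CO[Si](c1ccccc1)(c1ccccc1)C(C)(C)C | intermediate
8 | (2R,3R)-2-(but-3-en-1-yl)-2-{[tert-butyl(diphenyl)silyl]oxymethyl}-3-(triethylsilyloxy)cyclopentan-1-one | O=C1CC[C@@H](O[Si](CC)(CC)CC)[C@@]1(CCC=C)CO[Si](c1ccccc1)(c1ccccc1)C(C)(C)C | intermediate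
9 | 2,2-dimethoxyacetaldehyde | COC(OC)C=O | starting material
10 | lithium enolate of 8 (C7=C8–OLi) | [Li+].[O-]C1=CC[C@@H](O[Si](CC)(CC)CC)[C@@]1(CCC=C)CO[Si](c1ccccc1)(c1ccccc1)C(C)(C)C | intermediate (not isolated)
11 | aldol adduct of 8: 5-(1-hydroxy-2,2-dimethoxyethyl) ketone, mixture at the two new centres | O=C1C(C(O)C(OC)OC)C[C@@H](O[Si](CC)(CC)CC)[C@@]1(CCC=C)CO[Si](c1ccccc1)(c1ccccc1)C(C)(C)C | intermediate
12 | methanesulfonate of 11 | O=C1C(C(OS(C)(=O)=O)C(OC)OC)C[C@@H](O[Si](CC)(CC)CC)[C@@]1(CCC=C)CO[Si](c1ccccc1)(c1ccccc1)C(C)(C)C | intermediate (not isolated)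
13 | (2R,3R,5E)-2-(but-3-en-1-yl)-2-{[tert-butyl(diphenyl)silyl]oxymethyl}-5-(2,2-dimethoxyethylidene)-3-(triethylsilyloxy)cyclopentan-1-one | O=C1/C(=C/C(OC)OC)C[C@@H](O[Si](CC)(CC)CC)[C@@]1(CCC=C)CO[Si](c1ccccc1)(c1ccccc1)C(C)(C)C | intermediate
14 | lithium enolate formed by 1,4-reduction of 13 | [Li+].[O-]C1=C(CC(OC)OC)C[C@@H](O[Si](CC)(CC)CC)[C@@]1(CCC=C)CO[Si](c1ccccc1)(c1ccccc1)C(C)(C)C | intermediate (not isolated)
15 | (2R,3R,5R)-2-(but-3-en-1-yl)-2-{[tert-butyl(diphenyl)silyl]oxymethyl}-5-(2,2-dimethoxyethyl)-3-(triethylsilyloxy)cyclopentan-1-one (arm cis to OSiEt3) | O=C1[C@@H](CC(OC)OC)C[C@@H](O[Si](CC)(CC)CC)[C@@]1(CCC=C)CO[Si](c1ccccc1)(c1ccccc1)C(C)(C)C | intermediate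
16 | 3-chloro-2-(chloromethyl)prop-1-ene | C=C(CCl)CCl | starting material
17 | (4-methoxyphenyl)methanol | COc1ccc(CO)cc1 | starting material
18 | 1-({[2-(chloromethyl)prop-2-en-1-yl]oxy}methyl)-4-methoxybenzene | C=C(CCl)COCc1ccc(OC)cc1 | intermediate
19 | {2-[(4-methoxybenzyloxy)methyl]prop-2-en-1-yl}zinc chloride | C=C(C[Zn]Cl)COCc1ccc(OC)cc1 | intermediate (not isolated)
20 | (1S,2R,3R,5R)-2-(but-3-en-1-yl)-2-{[tert-butyl(diphenyl)silyl]oxymethyl}-5-(2,2-dimethoxyethyl)-1-{2-[(4-methoxybenzyloxy)methyl]prop-2-en-1-yl}-3-(triethylsilyloxy)cyclopentan-1-ol | C=CCC[C@@]1(CO[Si](c2ccccc2)(c2ccccc2)C(C)(C)C)[C@H](O[Si](CC)(CC)CC)C[C@H](CC(OC)OC)[C@@]1(O)CC(=C)COCc1ccc(OC)cc1 | intermediate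
21 | cis-fused (4R,5R,7R,8S)-bicyclo[5.3.0]dec-1(10)-ene (cyclopentane C4–C8, cycloheptene C4–C3–C2–C1=C10–C9–C8) with C4 CH2OTBDPS, C5 OSiEt3, C7 CH2CH(OMe)2, C8 OH and C10 CH2OPMB, the four cyclopentane substituents on one face | CC(C)(C)[Si](c1ccccc1)(c1ccccc1)OC[C@@]12CCC=C(COCc3ccc(OC)cc3)C[C@]1(O)[C@@H](CC(OC)OC)C[C@H]2O[Si](CC)(CC)CC | intermediate
22 | C5,C8-diol corresponding to 21 (C5 OH secondary, C8 OH tertiary) | CC(C)(C)[Si](c1ccccc1)(c1ccccc1)OC[C@@]12CCC=C(COCc3ccc(OC)cc3)C[C@]1(O)[C@@H](CC(OC)OC)C[C@H]2O | intermediate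
23 | C5 methanesulfonate of 22 with free C8 tertiary alcohol (key precursor) | CC(C)(C)[Si](c1ccccc1)(c1ccccc1)OC[C@@]12CCC=C(COCc3ccc(OC)cc3)C[C@]1(O)[C@@H](CC(OC)OC)C[C@H]2OS(C)(=O)=O | intermediate
24 | potassium C8-alkoxide of 23 | [K+].CC(C)(C)[Si](c1ccccc1)(c1ccccc1)OC[C@@]12CCC=C(COCc3ccc(OC)cc3)C[C@]1([O-])[C@@H](CC(OC)OC)C[C@H]2OS(C)(=O)=O | intermediate (not isolated)
25 | (7R)-cyclodeca-1(10),4-dien-8-one with ring-cis C1=C10, ring-trans C4=C5, C4 CH2OTBDPS, C7 CH2CH(OMe)2 and C10 CH2OPMB (key product) | COC(OC)C[C@H]1C\C=C(CO[Si](c2ccccc2)(c2ccccc2)C(C)(C)C)\CC/C=C(COCc2ccc(OC)cc2)\CC1=O | intermediate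
26 | (7R,8S)-cyclodecadien-8-ol derived from 25 | COC(OC)C[C@H]1C\C=C(CO[Si](c2ccccc2)(c2ccccc2)C(C)(C)C)\CC/C=C(COCc2ccc(OC)cc2)\C[C@@H]1O | intermediate
27 | (7R,8S)-8,12-lactol (C12 hemiacetal, both epimers) | OC1C[C@H]2C\C=C(CO[Si](c3ccccc3)(c3ccccc3)C(C)(C)C)\CC/C=C(COCc3ccc(OC)cc3)\C[C@@H]2O1 | intermediate
28 | (7R,8S)-trans-fused 8,12-olide (γ-lactone) with C14 OPMB and C15 OTBDPS | O=C1C[C@H]2C\C=C(CO[Si](c3ccccc3)(c3ccccc3)C(C)(C)C)\CC/C=C(COCc3ccc(OC)cc3)\C[C@@H]2O1 | intermediate
29 | lithium enolate of lactone 28 | [Li+].[O-]C1=C[C@H]2C\C=C(CO[Si](c3ccccc3)(c3ccccc3)C(C)(C)C)\CC/C=C(COCc3ccc(OC)cc3)\C[C@@H]2O1 | intermediate (not isolated)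
30 | 11-(dimethylaminomethyl) lactone (C11 unassigned) | O=C1C(CN(C)C)[C@H]2C\C=C(CO[Si](c3ccccc3)(c3ccccc3)C(C)(C)C)\CC/C=C(COCc3ccc(OC)cc3)\C[C@@H]2O1 | intermediate
31 | 11-(trimethylammoniomethyl) lactone iodide | O=C1C(C[N+](C)(C)C)[C@H]2C\C=C(CO[Si](c3ccccc3)(c3ccccc3)C(C)(C)C)\CC/C=C(COCc3ccc(OC)cc3)\C[C@@H]2O1.[I-] | intermediate (not isolated)
32 | α-methylene lactone with C14 OPMB and C15 OTBDPS | C=C1C(=O)O[C@H]2C/C(COCc3ccc(OC)cc3)=C\CC/C(CO[Si](c3ccccc3)(c3ccccc3)C(C)(C)C)=C/C[C@H]12 | intermediate
33 | α-methylene lactone with C14 OPMB and free C15 OH | C=C1C(=O)O[C@H]2C/C(COCc3ccc(OC)cc3)=C\CC/C(CO)=C/C[C@H]12 | intermediate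
34 | (R)-3-chloro-2-hydroxy-2-methylpropanoic acid | OC(=O)[C@@](C)(O)CCl | starting material
35 | C15 (R)-3-chloro-2-hydroxy-2-methylpropanoate with C14 OPMB | C=C1C(=O)O[C@H]2C/C(COCc3ccc(OC)cc3)=C\CC/C(COC(=O)[C@@](C)(O)CCl)=C/C[C@H]12 | intermediate
36 | CNP0239315.1 | C=C1C(=O)O[C@H]2C/C(CO)=C\CC/C(COC(=O)[C@@](C)(O)CCl)=C/C[C@H]12 | target

## Step count and risks

Total step count: 23. Longest linear sequence: 22 steps (steps 1–9 and 11–23 from cyclopentane-1,3-dione); step 10 is a one-step side branch.

**Steps most likely to fail**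

1. Step 15 (Grob fragmentation). On the cyclopentane the C5–O bond may not reach the antiperiplanar alignment with C4–C8. The alkoxide could then transfer the mesyl group to O8, lose it through sulfene formation, or persist long enough to enolise the product (C7 epimerisation, conjugation of the β,γ-enone). Fallback: the route sets out again from diol 22, which is treated with Tf2O and 2,6-di-tert-butyl-4-methylpyridine in CH2Cl2 at −78 → −20 °C. The secondary hydroxyl is converted into the C5 trifluoromethanesulfonate F1, which is not isolated. With this far better nucleofuge the neutral tertiary hydroxyl should suffice as electron donor, so the same C4–C8 cleavage runs as a solvolytic push–pull fragmentation without strong base and returns to 25.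

2. Step 5 (desymmetrising reduction). The carbinol configuration is catalyst-controlled, but the incoming hydride may discriminate poorly between the two C4 arms. That would give the diastereomer with O5 trans to C15, which leads to the ring-cis C4=C5 alkene. Fallback: the route sets out from 6 and returns at 7 by exchanging the roles of the two ring oxygens.
   - The diastereomeric (2S,3R)-hydroxy ketone F2 from the same reduction is treated with Me4NBH(OAc)3 in MeCN/AcOH. Hydroxyl-directed hydride delivery gives the (1R,3R)-trans-diol F3, in which C4 is no longer a stereocentre and the two hydroxyls differ only in being cis to C15 or to the butenyl chain.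
   - TBAF gives the triol F4.
   - 2,2-Dimethoxypropane/PPTS engages only the hydroxyl cis to the hydroxymethyl group, as a cis-fused 1,3-dioxane, giving the acetonide alcohol F5.
   - Dess–Martin oxidation of the remaining hydroxyl gives the acetonide ketone F6, and aqueous acetic acid releases the (2R,3R)-dihydroxy ketone F7.
   - TBDPSCl/imidazole silylates the primary hydroxyl and gives 7.
   
   Because the ketone and carbinol carbons have changed places, F2 converges on the same enantiomer 7 as the directly formed product.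

3. Step 16 (C8 ketone reduction). The conformational preference of the ten-membered ring may override the catalyst, so that hydride enters the other carbonyl face. Fallback: the route sets out from 25, which is reduced with the opposite sense (substrate control with L-Selectride, or the enantiomeric catalyst) to the (7R,8R)-alcohol F8. Mitsunobu reaction with 4-nitrobenzoic acid (PPh3, DIAD) inverts C8 and gives the (8S)-4-nitrobenzoate F9. Methanolysis (K2CO3, MeOH) returns to 26.

## Further compounds

F1 | step 15 | C5 trifluoromethanesulfonate of diol 22 | CC(C)(C)[Si](c1ccccc1)(c1ccccc1)OC[C@@]12CCC=C(COCc3ccc(OC)cc3)C[C@]1(O)[C@@H](CC(OC)OC)C[C@H]2OS(=O)(=O)C(F)(F)F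
F2 | step 5 | (2S,3R)-2-(but-3-en-1-yl)-2-{[tert-butyl(diphenyl)silyl]oxymethyl}-3-hydroxycyclopentan-1-one (OH trans to the silyloxymethyl arm) | O=C1CC[C@@H](O)[C@]1(CCC=C)CO[Si](c1ccccc1)(c1ccccc1)C(C)(C)C
F3 | step 5 | (1R,3R)-2-(but-3-en-1-yl)-2-{[tert-butyl(diphenyl)silyl]oxymethyl}cyclopentane-1,3-diol | O[C@@H]1CC[C@@H](O)C1(CCC=C)CO[Si](c1ccccc1)(c1ccccc1)C(C)(C)C
F4 | step 5 | (1R,3R)-2-(but-3-en-1-yl)-2-(hydroxymethyl)cyclopentane-1,3-diol | O[C@@H]1CC[C@@H](O)C1(CCC=C)CO
F5 | step 5 | acetonide of F4 across the hydroxymethyl oxygen and the cis ring hydroxyl, remaining ring hydroxyl free | CC1(C)OC[C@@]2(CCC=C)[C@H](O)CC[C@H]2O1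
F6 | step 5 | acetonide ketone from F5 | CC1(C)OC[C@@]2(CCC=C)C(=O)CC[C@H]2O1
F7 | step 5 | (2R,3R)-2-(but-3-en-1-yl)-3-hydroxy-2-(hydroxymethyl)cyclopentan-1-one | O=C1CC[C@@H](O)[C@@]1(CCC=C)CO
F8 | step 16 | (7R,8R)-alcohol, C8 epimer of 26 | COC(OC)C[C@H]1C\C=C(CO[Si](c2ccccc2)(c2ccccc2)C(C)(C)C)\CC/C=C(COCc2ccc(OC)cc2)\C[C@H]1O
F9 | step 16 | (7R,8S)-4-nitrobenzoate | COC(OC)C[C@H]1C\C=C(CO[Si](c2ccccc2)(c2ccccc2)C(C)(C)C)\CC/C=C(COCc2ccc(OC)cc2)\C[C@@H]1OC(=O)c1ccc(cc1)[N+](=O)[O-]
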